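**Retrosynthetic overview**

1. Ring numbering used below: C1 = ring CH bearing the lactone oxygen, C2 = ring-fusion CH bearing the lactone carbon chain, C3 = tigloyloxy CH, C4 = CH2, C5 (methyl-bearing) and C6 = epoxide carbons, C7 = carbinol, C8 = CH2, C9 = formyl-bearing CH, C10 = CH2.
2. Endgame: the formyl group comes from an (E)-propenyl group on C9 (OsO4/NaIO4), the epoxide from the C7 allylic alcohol (hydroxyl-directed), the trans-lactone from carbonylation of a 1-bromovinyl group on C2 with SN2 inversion at C1, and the tiglate plus the C1 carbinol from one Evans–Tishchenko reduction of a C1 ketone.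
3. Key disconnection C9–C10: the 10-membered carbocycle is made by a transannular Claisen ring contraction of a 12-membered 2-methylene oxacycle (macrolactone, then methylenation). The enabling feature is that the formyl-bearing C9 sits 1,3 to the oxygenated C1 through the lone methylene C10, so C1(=O)–C10H2–C9–C=C inside the 10-membered ring is a γ,δ-unsaturated ketone retron.
4. The seco acid is built linearly: carboalumination (E-C5=C6), Keck allylation (C7), Evans syn-aldol (C2, C3), and cross-metathesis with (S)-but-3-en-2-ol, whose carbinol centre later controls C9.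
5. Order of ring formation: 12-membered lactone (macrolactonisation), then 10-membered carbocycle (key step), then γ-lactone, then epoxide.

Key step: step 14

Remark on the chemistry: the C9 aldehyde of the target is epimerisable and its C9 epimer could be trapped as a lactol by the C7 hydroxyl, so the formyl group is unveiled last under buffered conditions; compounds 1, 9, 10, 16 and 24 are assumed to be purchased.

**Step 1**
Reactants: 1 tert-butyl(but-3-yn-1-yloxy)dimethylsilane
Product: 3 (E)-5-(tert-butyldimethylsilyloxy)-3-methylpent-2-en-1-ol, via alkenylalane 2 (not isolated)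
Conditions: AlMe3, Cp2ZrCl2 (cat.), CH2Cl2, 0 °C to rt; n-BuLi, THF, −78 °C; (CH2O)n, −78 °C to rt
Reagents that add atoms: trimethylaluminium, C[Al](C)C; formaldehyde (from paraformaldehyde), C=O
Why: Zirconium-catalysed syn-carboalumination (Negishi) places CH3 on the internal alkyne carbon with aluminium cis to it, and the derived alanate adds to formaldehyde with retention, which fixes the E-trisubstituted C5=C6 alkene.

**Step 2**
Reactants: 3 (E)-5-(tert-butyldimethylsilyloxy)-3-methylpent-2-en-1-ol
Product: 4 (E)-5-(tert-butyldimethylsilyloxy)-3-methylpent-2-enal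
Conditions: MnO2, CH2Cl2, rt
Reagents that add atoms: none
Why: MnO2 oxidises only the allylic alcohol (allylic oxidation) and should leave the silyl ether and the alkene geometry untouched.

**Step 3**
Reactants: 4 (E)-5-(tert-butyldimethylsilyloxy)-3-methylpent-2-enal
Product: 5 (4S,5E)-8-(tert-butyldimethylsilyloxy)-6-methylocta-1,5-dien-4-ol
Conditions: (S)-BINOL (20 mol %), Ti(OiPr)4 (10 mol %), 4 Å MS, CH2Cl2; allyltributylstannane, −20 °C; aq NaHCO3
Reagents that add atoms: allyltributylstannane, C=CC[Sn](CCCC)(CCCC)CCCC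
Why: Keck asymmetric allylation, in which the (S)-BINOL–titanium Lewis acid should direct the allylstannane to the Si face of the enal and so set the C7 carbinol as S.

**Step 4**
Reactants: 5 (4S,5E)-8-(tert-butyldimethylsilyloxy)-6-methylocta-1,5-dien-4-ol
Product: 6 (4S,5E)-4,8-bis(tert-butyldimethylsilyloxy)-6-methylocta-1,5-diene
Conditions: TBSCl, imidazole, DMF, rt
Reagents that add atoms: tert-butyldimethylsilyl chloride, CC(C)(C)[Si](C)(C)Cl
Why: Standard silylation of the secondary allylic alcohol protects C7–O until after the tiglate and lactone are in place.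

**Step 5**
Reactants: 6 (4S,5E)-4,8-bis(tert-butyldimethylsilyloxy)-6-methylocta-1,5-diene
Product: 7 (3E,5S)-5-(tert-butyldimethylsilyloxy)-3-methylocta-3,7-dien-1-ol
Conditions: HF·pyridine, pyridine, THF, 0 °C
Reagents that add atoms: none
Why: Selective desilylation, because the unhindered primary silyl ether is cleaved much faster than the secondary allylic one under buffered HF·pyridine.

**Step 6**
Reactants: 7 (3E,5S)-5-(tert-butyldimethylsilyloxy)-3-methylocta-3,7-dien-1-ol
Product: 8 (3E,5S)-5-(tert-butyldimethylsilyloxy)-3-methylocta-3,7-dienal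
Conditions: Dess–Martin periodinane, NaHCO3, CH2Cl2, 0 °C; used at once
Reagents that add atoms: none
Why: Buffered Dess–Martin oxidation should give the β,γ-unsaturated aldehyde without migration of the trisubstituted double bond into conjugation.

**Step 7**
Reactants: 9 3-bromobut-3-enoic acid; 10 (R)-4-benzyloxazolidin-2-one
Product: 12 (R)-4-benzyl-3-(3-bromobut-3-enoyl)oxazolidin-2-one, via mixed pivalic anhydride 11 (not isolated)
Conditions: t-BuCOCl, Et3N, THF, −20 °C; then 10, LiCl, −20 °C to rt
Reagents that add atoms: none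
Why: N-acylation through the mixed pivalic anhydride with LiCl/Et3N avoids strong base, so the β,γ-unsaturated bromoalkene should not isomerise.

**Step 8**
Reactants: 12 (R)-4-benzyl-3-(3-bromobut-3-enoyl)oxazolidin-2-one; 8 (3E,5S)-5-(tert-butyldimethylsilyloxy)-3-methylocta-3,7-dienal
Product: 14 (R)-4-benzyl-3-[(2R,3S,5E,7S)-2-(1-bromovinyl)-7-(tert-butyldimethylsilyloxy)-3-hydroxy-5-methyldeca-5,9-dienoyl]oxazolidin-2-one, via boron enolate 13 (not isolated)
Conditions: Bu2BOTf, i-Pr2NEt, CH2Cl2, −78 to 0 °C; 8, −78 to 0 °C; pH 7 buffer, MeOH, H2O2, 0 °C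
Reagents that add atoms: none
Why: Evans syn-aldol, in which the Z boron enolate reacts through a chair transition state on the face away from the benzyl group of the (R)-auxiliary and sets C2 and C3 together as the 2,3-syn pair, the remote C7 centre being too far to interfere.

**Step 9**
Reactants: 14 aldol adduct
Product: 15 (R)-4-benzyl-3-[(2R,3S,5E,7S)-2-(1-bromovinyl)-7-(tert-butyldimethylsilyloxy)-5-methyl-3-(triethylsilyloxy)deca-5,9-dienoyl]oxazolidin-2-one
Conditions: Et3SiOTf, 2,6-lutidine, CH2Cl2, −78 °C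
Reagents that add atoms: triethylsilyl trifluoromethanesulfonate, CC[Si](CC)(CC)OS(=O)(=O)C(F)(F)F
Why: Silylation with a triethylsilyl group gives a C3 ether that can later be removed in the presence of the C7 tert-butyldimethylsilyl ether.

**Step 10**
Reactants: 15 triethylsilyl ether; 16 (S)-but-3-en-2-ol
Product: 17 (R)-4-benzyl-3-[(2R,3S,5E,7S,9E,11S)-2-(1-bromovinyl)-7-(tert-butyldimethylsilyloxy)-11-hydroxy-5-methyl-3-(triethylsilyloxy)dodeca-5,9-dienoyl]oxazolidin-2-one
Conditions: second-generation Hoveyda–Grubbs catalyst RuCl2(H2IMes)(=CH-C6H4-2-OiPr) (10 mol %), 16 (5 equiv), CH2Cl2, 40 °C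
Reagents that add atoms: none
Why: Cross-metathesis of the monosubstituted alkene with a secondary allylic alcohol should be E-selective, the trisubstituted alkene and the hindered 1-bromovinyl group should be spectators, and the new carbinol centre is bought in with 16.

**Step 11**
Reactants: 17 cross-metathesis product
Product: 19 (2R,3S,5E,7S,9E,11S)-2-(1-bromovinyl)-7-(tert-butyldimethylsilyloxy)-11-hydroxy-5-methyl-3-(triethylsilyloxy)dodeca-5,9-dienoic acid, via peroxy acid 18 (not isolated)
Conditions: LiOH, H2O2, THF/H2O, 0 °C; Na2SO3; HCl to pH 4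
Reagents that add atoms: lithium hydroperoxide (formed from LiOH and H2O2), [Li+].[O-]O
Why: Evans auxiliary cleavage, in which hydroperoxide attacks the exocyclic imide carbonyl selectively and should not epimerise C2, sulfite then reducing the peroxy acid to the acid.

**Step 12**
Reactants: 19 seco acid
Product: 20 (3R,4S,6E,8S,10E,12S)-3-(1-bromovinyl)-8-(tert-butyldimethylsilyloxy)-6,12-dimethyl-4-(triethylsilyloxy)oxacyclododeca-6,10-dien-2-one
Conditions: 2-methyl-6-nitrobenzoic anhydride, DMAP, CH2Cl2, rt, syringe-pump addition (final 1 mM)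
Reagents that add atoms: none
Why: Shiina macrolactonisation, in which mixed-anhydride activation at room temperature and high dilution should close the 12-membered lactone through the only free hydroxyl group.

**Step 13**
Reactants: 20 macrolactone
Product: 21 (3R,4S,6E,8S,10E,12S)-3-(1-bromovinyl)-8-(tert-butyldimethylsilyloxy)-6,12-dimethyl-2-methylidene-4-(triethylsilyloxy)oxacyclododeca-6,10-diene
Conditions: Tebbe reagent Cp2Ti(μ-Cl)(μ-CH2)AlMe2, pyridine, THF/toluene, −40 °C to rt; aq NaOH; basic Al2O3
Reagents that add atoms: Tebbe reagent, C[Al-]1(C)C[Ti]([Cl+]1)(C1C=CC=C1)C1C=CC=C1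
Why: Tebbe methylenation of the lactone carbonyl is non-basic, so the epimerisable C2 centre, the silyl ethers and the bromoalkene should survive, and it turns the lactone into the cyclic allyl vinyl ether needed next.

**Step 14**
Reactants: 21 cyclic allyl vinyl ether
Product: 22 (2R,3S,5E,7S,9S)-2-(1-bromovinyl)-7-(tert-butyldimethylsilyloxy)-5-methyl-9-[(E)-prop-1-enyl]-3-(triethylsilyloxy)cyclodec-5-en-1-one
Conditions: toluene (5 mM, degassed), i-Pr2NEt (trace), base-washed sealed tube, 150 °C
Reagents that add atoms: none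
Why: Proposed new method: a thermal, concerted, suprafacial [3,3]-sigmatropic (Claisen) shift of the allyl vinyl ether unit CH2=C(–O)–O–CH(CH3)–CH=CH embedded in the 12-membered ring forms the C10–C9 bond as the C–O bond breaks, so the exocyclic methylene carbon enters the ring as C10 while the oxygen, the carbinol carbon and its neighbour leave it as the C1 carbonyl oxygen and an (E)-propenyl branch. The closest known reaction types are the Claisen rearrangement of 2-methylene oxacycles made by ester methylenation (known in the ring-enlarging sense) and the ester-enolate Claisen ring contraction of macrolides, and the C=O bond formed should outweigh the strain of the new E-cyclodecenone. The 10-membered carbocycle is closed in a transannular mode, the six-membered transition state being bridged at its 2- and 6-positions (C1 and C9) by the seven-atom chain C2–C8, which can sit pseudo-equatorially. The only new stereocentre, C9, is set by 1,3-chirality transfer from the (S)-carbinol carbon across the E-alkene: C10 bonds to the face from which the oxygen leaves in the conformer that keeps the methyl group anti to the alkene, and because the vinyl ether terminus is an unsubstituted CH2 the outcome is the same for chair and boat. The step needs the [3,3] shift to beat acid-catalysed hydrolysis or isomerisation of the enol ether and epimerisation of C2 in the product, which neutral thermal conditions, an amine trace and base-washed glass should secure, and the 1-bromovinyl group cannot compete because it forms only a 1,4-diene with the enol ether. The E/Z ratio of the propenyl group in 22 should report directly on the fidelity of the chirality transfer.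

**Step 15**
Reactants: 22 cyclodecenone
Product: 23 (2R,3S,5E,7S,9S)-2-(1-bromovinyl)-7-(tert-butyldimethylsilyloxy)-3-hydroxy-5-methyl-9-[(E)-prop-1-enyl]cyclodec-5-en-1-one
Conditions: HF·pyridine, pyridine, THF, 0 °C
Reagents that add atoms: none
Why: Selective desilylation, since a secondary triethylsilyl ether is cleaved far faster than the secondary allylic tert-butyldimethylsilyl ether and buffered HF should avoid retro-aldol opening of the β-hydroxy ketone.

**Step 16**
Reactants: 23 β-hydroxy ketone; 24 (E)-2-methylbut-2-enal (tiglaldehyde)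
Product: 25 C3 tiglate of the 1,3-anti diol (ring as in 23; C1–OH anti to C3–O and cis to the C2 bromovinyl group; C3–O–CO–C(CH3)=CH–CH3, E)
Conditions: SmI2 (0.3 equiv), 24 (6 equiv), THF, −10 °C
Reagents that add atoms: none
Why: Evans–Tishchenko reduction, in which the samarium-bound hemiacetal formed from the C3 hydroxyl and tiglaldehyde delivers hydride intramolecularly to the C1 ketone through a six-membered transition state, so the C1 carbinol is set 1,3-anti and the tiglate lands on C3–O in the same event.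

**Step 17**
Reactants: 25 hydroxy tiglate
Product: 26 C1 methanesulfonate of 25
Conditions: MsCl, Et3N, CH2Cl2, 0 °C
Reagents that add atoms: methanesulfonyl chloride, CS(=O)(=O)Cl
Why: Sulfonylation of the only free hydroxyl turns the 1,3-anti C1 oxygen into a leaving group for the inversion that follows.

**Step 18**
Reactants: 26 mesylate
Product: 28 trans-fused α-methylene-γ-butyrolactone (C1–O/C2–C) carrying the C3 tiglate, C7–OTBS, the (E)-C5=C6 alkene and the C9 (E)-propenyl group, via acrylic acid 27 (not isolated)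
Conditions: Pd(OAc)2 (10 mol %), 1,1'-bis(diphenylphosphino)ferrocene (12 mol %), CO (1 atm), H2O, Et3N, DMF, 60 °C
Reagents that add atoms: carbon monoxide, [C-]#[O+]; water, O
Why: Palladium-catalysed hydroxycarbonylation of the alkenyl bromide gives the 2-substituted acrylic acid, whose carboxylate should displace the C1 mesylate in a 5-exo-tet SN2 reaction with inversion, converting the 1,3-anti alcohol into the trans-fused lactone with C1–O syn to C3–O.

**Step 19**
Reactants: 28 silyl-protected lactone
Product: 29 C7 allylic alcohol of 28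
Conditions: HF·pyridine, THF, 0 °C to rt
Reagents that add atoms: none
Why: Acidic fluoride desilylation should free the C7 hydroxyl without touching the methylene lactone or the tiglate, which basic fluoride sources might attack.

**Step 20**
Reactants: 29 allylic alcohol
Product: 30 5,6-epoxide of 29 (trans-epoxide, oxygen syn to C7–OH)
Conditions: VO(acac)2 (5 mol %), t-BuOOH, CH2Cl2, 0 °C
Reagents that add atoms: tert-butyl hydroperoxide, CC(C)(C)OO
Why: Vanadium-catalysed hydroxyl-directed epoxidation should touch only the allylic-alcohol alkene, and with C7–H eclipsing the alkene (A(1,3) strain with the cis methyl group) the hydroxyl lies on the peripheral face, so oxygen is delivered syn to it (threo) to give the C5/C6 configuration of the target.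

**Step 21**
Reactants: 30 epoxy alcohol
Product: 32 target CNP0307768.2, via vicinal diol 31 (not isolated)
Conditions: OsO4 (2 mol %), NaIO4, 2,6-lutidine, dioxane/H2O, rt
Reagents that add atoms: osmium tetroxide, O=[Os](=O)(=O)=O; sodium periodate, [Na+].[O-]I(=O)(=O)=O
Why: Johnson–Lemieux cleavage, in which OsO4 should dihydroxylate the only electron-rich alkene (the conjugated tiglate and methylene lactone react far more slowly), periodate cleaves the diol to the C9 aldehyde, and the lutidine buffer protects the epimerisable C9 centre.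

**Compound list**

1 | tert-butyl(but-3-yn-1-yloxy)dimethylsilane | C#CCCO[Si](C)(C)C(C)(C)C | starting material
2 | [(E)-4-(tert-butyldimethylsilyloxy)-2-methylbut-1-enyl]dimethylalane | C[Al](C)/C=C(\C)CCO[Si](C)(C)C(C)(C)C | intermediate (not isolated)
3 | (E)-5-(tert-butyldimethylsilyloxy)-3-methylpent-2-en-1-ol | OC/C=C(\C)CCO[Si](C)(C)C(C)(C)C | intermediate
4 | (E)-5-(tert-butyldimethylsilyloxy)-3-methylpent-2-enal | O=C/C=C(\C)CCO[Si](C)(C)C(C)(C)C | intermediate
5 | (4S,5E)-8-(tert-butyldimethylsilyloxy)-6-methylocta-1,5-dien-4-ol | C=CC[C@H](O)/C=C(\C)CCO[Si](C)(C)C(C)(C)C | intermediate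
6 | (4S,5E)-4,8-bis(tert-butyldimethylsilyloxy)-6-methylocta-1,5-diene | C=CC[C@H](O[Si](C)(C)C(C)(C)C)/C=C(\C)CCO[Si](C)(C)C(C)(C)C | intermediate
7 | (3E,5S)-5-(tert-butyldimethylsilyloxy)-3-methylocta-3,7-dien-1-ol | C=CC[C@H](O[Si](C)(C)C(C)(C)C)/C=C(\C)CCO | intermediate
8 | (3E,5S)-5-(tert-butyldimethylsilyloxy)-3-methylocta-3,7-dienal | C=CC[C@H](O[Si](C)(C)C(C)(C)C)/C=C(\C)CC=O | intermediate
9 | 3-bromobut-3-enoic acid | OC(=O)CC(Br)=C | starting material
10 | (R)-4-benzyloxazolidin-2-one | O=C1OC[C@@H](Cc2ccccc2)N1 | starting material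
11 | 3-bromobut-3-enoic pivalic anhydride | C=C(Br)CC(=O)OC(=O)C(C)(C)C | intermediate (not isolated)
12 | (R)-4-benzyl-3-(3-bromobut-3-enoyl)oxazolidin-2-one | C=C(Br)CC(=O)N1[C@H](Cc2ccccc2)COC1=O | intermediate
13 | dibutylboron (Z)-enolate of 12 | CCCCB(CCCC)O/C(=C\C(Br)=C)N1[C@H](Cc2ccccc2)COC1=O | intermediate (not isolated)
14 | (R)-4-benzyl-3-[(2R,3S,5E,7S)-2-(1-bromovinyl)-7-(tert-butyldimethylsilyloxy)-3-hydroxy-5-methyldeca-5,9-dienoyl]oxazolidin-2-one | O=C1OC[C@@H](Cc2ccccc2)N1C(=O)[C@H](C(Br)=C)[C@@H](O)C/C(C)=C/[C@H](CC=C)O[Si](C)(C)C(C)(C)C | intermediate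
15 | (R)-4-benzyl-3-[(2R,3S,5E,7S)-2-(1-bromovinyl)-7-(tert-butyldimethylsilyloxy)-5-methyl-3-(triethylsilyloxy)deca-5,9-dienoyl]oxazolidin-2-one | O=C1OC[C@@H](Cc2ccccc2)N1C(=O)[C@H](C(Br)=C)[C@@H](O[Si](CC)(CC)CC)C/C(C)=C/[C@H](CC=C)O[Si](C)(C)C(C)(C)C | intermediate
16 | (S)-but-3-en-2-ol | C[C@H](O)C=C | starting material
17 | (R)-4-benzyl-3-[(2R,3S,5E,7S,9E,11S)-2-(1-bromovinyl)-7-(tert-butyldimethylsilyloxy)-11-hydroxy-5-methyl-3-(triethylsilyloxy)dodeca-5,9-dienoyl]oxazolidin-2-one | O=C1OC[C@@H](Cc2ccccc2)N1C(=O)[C@H](C(Br)=C)[C@@H](O[Si](CC)(CC)CC)C/C(C)=C/[C@H](C/C=C/[C@H](C)O)O[Si](C)(C)C(C)(C)C | intermediate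
18 | (2R,3S,5E,7S,9E,11S)-2-(1-bromovinyl)-7-(tert-butyldimethylsilyloxy)-11-hydroxy-5-methyl-3-(triethylsilyloxy)dodeca-5,9-dieneperoxoic acid | OOC(=O)[C@H](C(Br)=C)[C@@H](O[Si](CC)(CC)CC)C/C(C)=C/[C@H](C/C=C/[C@H](C)O)O[Si](C)(C)C(C)(C)C | intermediate (not isolated)
19 | (2R,3S,5E,7S,9E,11S)-2-(1-bromovinyl)-7-(tert-butyldimethylsilyloxy)-11-hydroxy-5-methyl-3-(triethylsilyloxy)dodeca-5,9-dienoic acid | OC(=O)[C@H](C(Br)=C)[C@@H](O[Si](CC)(CC)CC)C/C(C)=C/[C@H](C/C=C/[C@H](C)O)O[Si](C)(C)C(C)(C)C | intermediate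
20 | (3R,4S,6E,8S,10E,12S)-3-(1-bromovinyl)-8-(tert-butyldimethylsilyloxy)-6,12-dimethyl-4-(triethylsilyloxy)oxacyclododeca-6,10-dien-2-one | O=C1O[C@@H](C)/C=C/C[C@H](O[Si](C)(C)C(C)(C)C)/C=C(C)/C[C@H](O[Si](CC)(CC)CC)[C@H]1C(Br)=C | intermediate
21 | (3R,4S,6E,8S,10E,12S)-3-(1-bromovinyl)-8-(tert-butyldimethylsilyloxy)-6,12-dimethyl-2-methylidene-4-(triethylsilyloxy)oxacyclododeca-6,10-diene | C=C1O[C@@H](C)/C=C/C[C@H](O[Si](C)(C)C(C)(C)C)/C=C(C)/C[C@H](O[Si](CC)(CC)CC)[C@H]1C(Br)=C | intermediate
22 | (2R,3S,5E,7S,9S)-2-(1-bromovinyl)-7-(tert-butyldimethylsilyloxy)-5-methyl-9-[(E)-prop-1-enyl]-3-(triethylsilyloxy)cyclodec-5-en-1-one | O=C1C[C@@H](/C=C/C)C[C@H](O[Si](C)(C)C(C)(C)C)/C=C(C)/C[C@H](O[Si](CC)(CC)CC)[C@H]1C(Br)=C | intermediate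
23 | (2R,3S,5E,7S,9S)-2-(1-bromovinyl)-7-(tert-butyldimethylsilyloxy)-3-hydroxy-5-methyl-9-[(E)-prop-1-enyl]cyclodec-5-en-1-one | O=C1C[C@@H](/C=C/C)C[C@H](O[Si](C)(C)C(C)(C)C)/C=C(C)/C[C@H](O)[C@H]1C(Br)=C | intermediate
24 | (E)-2-methylbut-2-enal (tiglaldehyde) | C/C=C(\C)C=O | starting material
25 | C3 (E)-2-methylbut-2-enoate of the 1,3-anti diol (C1–OH anti to C3–O, cis to the C2 1-bromovinyl group; C7–OTBS; C9 (E)-propenyl) | O[C@H]1C[C@@H](/C=C/C)C[C@H](O[Si](C)(C)C(C)(C)C)/C=C(C)/C[C@H](OC(=O)/C(C)=C/C)[C@H]1C(Br)=C | intermediate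
26 | C1 methanesulfonate of 25 | CS(=O)(=O)O[C@H]1C[C@@H](/C=C/C)C[C@H](O[Si](C)(C)C(C)(C)C)/C=C(C)/C[C@H](OC(=O)/C(C)=C/C)[C@H]1C(Br)=C | intermediate
27 | 2-substituted acrylic acid from 26 (Br replaced by CO2H, mesylate intact) | CS(=O)(=O)O[C@H]1C[C@@H](/C=C/C)C[C@H](O[Si](C)(C)C(C)(C)C)/C=C(C)/C[C@H](OC(=O)/C(C)=C/C)[C@H]1C(=C)C(=O)O | intermediate (not isolated)
28 | trans-fused α-methylene-γ-butyrolactone with C3 tiglate, C7–OTBS, (E)-C5=C6 and C9 (E)-propenyl | C=C1C(=O)O[C@@H]2C[C@@H](/C=C/C)C[C@H](O[Si](C)(C)C(C)(C)C)/C=C(C)/C[C@H](OC(=O)/C(C)=C/C)[C@@H]12 | intermediate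
29 | C7 allylic alcohol of 28 | C=C1C(=O)O[C@@H]2C[C@@H](/C=C/C)C[C@H](O)/C=C(C)/C[C@H](OC(=O)/C(C)=C/C)[C@@H]12 | intermediate
30 | 5,6-epoxide of 29 (trans-epoxide, oxygen syn to C7–OH) | C=C1C(=O)O[C@@H]2C[C@@H](/C=C/C)C[C@H](O)[C@H]3O[C@]3(C)C[C@H](OC(=O)/C(C)=C/C)[C@@H]12 | intermediate
31 | vicinal diol from syn-dihydroxylation of the propenyl group of 30 (either face; the two new carbinol centres are left undefined) | C=C1C(=O)O[C@@H]2C[C@@H](C(O)C(C)O)C[C@H](O)[C@H]3O[C@]3(C)C[C@H](OC(=O)/C(C)=C/C)[C@@H]12 | intermediate (not isolated)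
32 | CNP0307768.2 | C=C1C(=O)O[C@@H]2C[C@@H](C=O)C[C@H](O)[C@H]3O[C@]3(C)C[C@H](OC(=O)/C(C)=C/C)[C@@H]12 | target

**Step count and risks**

Total steps: 21. Longest linear sequence: 20 steps (steps 1–6 and 8–21, from 1); step 7 is the only side branch.

Steps most likely to fail:

1. Step 14 (proposed new method). The ring-contracting [3,3] shift may be slowed by transannular strain in the transition state, so that acid-catalysed hydrolysis or double-bond migration of the enol ether, or thermal decomposition, wins. The chirality transfer may also leak through the conformer with the methyl group syn to the alkene. The fallback forms the C9–C10 bond by the same, well-known Claisen chemistry on an open chain and closes the ring at C2–C3 by an aldol reaction. It sets out from 6: cross-metathesis with 16 (second-generation Hoveyda–Grubbs catalyst) should give (2S,3E,6S,7E)-6,10-bis(tert-butyldimethylsilyloxy)-8-methyldeca-3,7-dien-2-ol F1. Esterification with 9 (N,N'-diisopropylcarbodiimide, DMAP cat., 0 °C) gives the 3-bromobut-3-enoate ester F2, and Tebbe methylenation gives the open-chain allyl vinyl ether F3. Heating in toluene (120 °C) gives, with the same 1,3-chirality transfer, the open-chain ketone F4. HF·pyridine frees the primary alcohol F5 and Dess–Martin oxidation gives the keto aldehyde F6. Bu2BOTf/i-Pr2NEt at high dilution should then enolise the more acidic C2 methylene as the Z-enolate and close the 10-membered ring by a syn-aldol reaction; its facial selectivity would have to be checked. The route is rejoined at 23.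

2. Step 16. Hydride transfer from the conjugated hemiacetal of tiglaldehyde may be slow in the medium ring, leaving time for retro-aldol ring opening, dehydration of the β-hydroxy ketone or acyl migration. The fallback separates reduction and acylation and sets out from 22. LiBH(s-Bu)3 in THF at −78 °C should attack the ketone anti to the C2–C3 ring bond (Felkin–Anh) and give the C1 alcohol F7 with the same C1 configuration as in 25. MsCl/Et3N gives the mesylate F8, HF·pyridine removes the triethylsilyl group to give the C3 alcohol F9, and tiglic acid with 2,4,6-trichlorobenzoyl chloride, Et3N and DMAP acylates C3–O. The route is rejoined at 26.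

3. Step 18. The secondary mesylate may eliminate or hydrolyse before the carboxylate is formed, or the alkenylpalladium intermediate may insert into a ring alkene instead of CO. The fallback decouples carbonylation from lactonisation and sets out from 26. Palladium-catalysed alkoxycarbonylation with 2-(trimethylsilyl)ethanol (Pd(OAc)2, 1,1'-bis(diphenylphosphino)ferrocene, CO, Et3N, DMF, 50 °C, no water) gives the 2-(trimethylsilyl)ethyl acrylate ester F10. Bu4NF in THF then releases the carboxylate, which displaces the mesylate with inversion, and removes the C7 silyl ether in the same operation. The route is rejoined at 29.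

**Further compounds**

F1 | step 14 | (2S,3E,6S,7E)-6,10-bis(tert-butyldimethylsilyloxy)-8-methyldeca-3,7-dien-2-ol | C[C@H](O)/C=C/C[C@H](O[Si](C)(C)C(C)(C)C)/C=C(\C)CCO[Si](C)(C)C(C)(C)C
F2 | step 14 | (2S,3E,6S,7E)-6,10-bis(tert-butyldimethylsilyloxy)-8-methyldeca-3,7-dien-2-yl 3-bromobut-3-enoate | C=C(Br)CC(=O)O[C@@H](C)/C=C/C[C@H](O[Si](C)(C)C(C)(C)C)/C=C(\C)CCO[Si](C)(C)C(C)(C)C
F3 | step 14 | 2-bromo-4-{[(2S,3E,6S,7E)-6,10-bis(tert-butyldimethylsilyloxy)-8-methyldeca-3,7-dien-2-yl]oxy}penta-1,4-diene | C=C(Br)CC(=C)O[C@@H](C)/C=C/C[C@H](O[Si](C)(C)C(C)(C)C)/C=C(\C)CCO[Si](C)(C)C(C)(C)C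
F4 | step 14 | (6S,8S,9E)-2-bromo-8,12-bis(tert-butyldimethylsilyloxy)-10-methyl-6-[(E)-prop-1-enyl]dodeca-1,9-dien-4-one | C=C(Br)CC(=O)C[C@@H](/C=C/C)C[C@H](O[Si](C)(C)C(C)(C)C)/C=C(\C)CCO[Si](C)(C)C(C)(C)C
F5 | step 14 | (6S,8S,9E)-2-bromo-8-(tert-butyldimethylsilyloxy)-12-hydroxy-10-methyl-6-[(E)-prop-1-enyl]dodeca-1,9-dien-4-one | C=C(Br)CC(=O)C[C@@H](/C=C/C)C[C@H](O[Si](C)(C)C(C)(C)C)/C=C(\C)CCO
F6 | step 14 | (3E,5S,7S)-11-bromo-5-(tert-butyldimethylsilyloxy)-3-methyl-9-oxo-7-[(E)-prop-1-enyl]dodeca-3,11-dienal | C=C(Br)CC(=O)C[C@@H](/C=C/C)C[C@H](O[Si](C)(C)C(C)(C)C)/C=C(\C)CC=O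
F7 | step 16 | C1 alcohol from hydride reduction of 22 (C1–OH cis to the C2 1-bromovinyl group, anti to C3–O; C3–OTES, C7–OTBS) | O[C@H]1C[C@@H](/C=C/C)C[C@H](O[Si](C)(C)C(C)(C)C)/C=C(C)/C[C@H](O[Si](CC)(CC)CC)[C@H]1C(Br)=C
F8 | step 16 | C1 methanesulfonate of F7 | CS(=O)(=O)O[C@H]1C[C@@H](/C=C/C)C[C@H](O[Si](C)(C)C(C)(C)C)/C=C(C)/C[C@H](O[Si](CC)(CC)CC)[C@H]1C(Br)=C
F9 | step 16 | C3 alcohol of F8 (triethylsilyl group removed) | CS(=O)(=O)O[C@H]1C[C@@H](/C=C/C)C[C@H](O[Si](C)(C)C(C)(C)C)/C=C(C)/C[C@H](O)[C@H]1C(Br)=C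
F10 | step 18 | 2-(trimethylsilyl)ethyl ester of acrylic acid 27 | CS(=O)(=O)O[C@H]1C[C@@H](/C=C/C)C[C@H](O[Si](C)(C)C(C)(C)C)/C=C(C)/C[C@H](OC(=O)/C(C)=C/C)[C@H]1C(=C)C(=O)OCC[Si](C)(C)C
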